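**Retrosynthetic overview**

1. Locants: C1 = ring CH carrying the side chain, C2/C3 = oxirane carbons (C2 methylated), C4 = methyl-bearing alkene carbon, C5 = alkene CH, C6 = quaternary carbon carrying the pyrone. The side chain comes from a syn aldol of pentan-3-one with a 2-substituted acrolein (from a C1–CH2CH2OH handle by oxidation and α-methylenation); the oxirane comes from face-selective epoxidation of C2=C3 of a cyclohexa-1,3-diene.
2. Carbocycle (key step): a propyne unit, used as a silylalkyne, is inserted between the vinylic iodide carbon C3 and the pyrone-activated C6–H of an acyclic precursor, forming C3–C4 and C5–C6; methylation of the resulting anion in the same flask sets quaternary C6.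
3. Enabling feature: C6 is bonded to the pyrone ring carbon next to the ring oxygen, so C6–H is a vinylogous carbon acid, and the MeC4=C5H alkene between C6 and C3 (sp2 at that stage, oxygenated later) is a masked propyne; the short C3–C2–C1–C6 tether rules out direct closure (cyclobutene).
4. The acyclic precursor comes from a vinylogous Mukaiyama–Michael addition of 2-methoxy-3,5,6-trimethylpyran-4-one to a (2E,4Z)-iododienoyl oxazolidinone, which sets C1.
5. Order of ring formation: pyrone ring, then carbocycle, then oxirane.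

Key step: step 12

Remark: for the boron aldol of step 17 it is assumed, as the usual reagent-control model for ethyl ketone (Z)-enolates, that (+)-Ipc ligands direct attack to the Re face of the aldehyde.

**Route**

Step 1
Reactants: 1 ethyl 2-methyl-3-oxopentanoate; 2 N-methoxy-N-methylacetamide
Product: 3 ethyl 2,4-dimethyl-3,5-dioxohexanoate
Conditions: NaH, THF, 0 °C; n-BuLi, 0 °C; then 2, −78 °C → rt; aq. NH4Cl
Reagents that add atoms: none
Why: γ-Acylation of the β-keto ester dianion (Huckin–Weiler) by the Weinreb amide, whose chelated tetrahedral adduct prevents over-addition, should give the β,δ-diketo ester.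

Step 2
Reactants: 3 ethyl 2,4-dimethyl-3,5-dioxohexanoate
Product: 4 4-hydroxy-3,5,6-trimethyl-2H-pyran-2-one
Conditions: DBU, toluene, reflux
Reagents that add atoms: none
Why: Lactonisation of the δ-ketone enol onto the ester with loss of ethanol is the standard triketide cyclisation to a 4-hydroxy-2-pyrone.

Step 3
Reactants: 4 4-hydroxy-3,5,6-trimethyl-2H-pyran-2-one
Product: 5 2-methoxy-3,5,6-trimethyl-4H-pyran-4-one
Conditions: MeOTf, CH2Cl2, rt; aq. NaHCO3
Reagents that add atoms: methyl triflate COS(=O)(=O)C(F)(F)F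
Why: The hard methylating agent should alkylate the lactone carbonyl oxygen, and deprotonation of the resulting 2-methoxy-4-hydroxypyrylium ion gives the α-methoxy-γ-pyrone rather than the 4-methoxy-α-pyrone.

Step 4
Reactants: 6 prop-2-yn-1-ol
Product: 7 (Z)-3-iodo-2-methylprop-2-en-1-ol
Conditions: MeMgBr (2.5 equiv), CuI (10 mol %), THF, −10 °C → rt; then I2, −40 → 0 °C
Reagents that add atoms: methylmagnesium bromide C[Mg]Br; iodine II
Why: Copper-catalysed anti-carbomagnesiation of the propargylic alkoxide gives a five-membered alkenylmagnesium chelate whose iodinolysis with retention places iodine cis to the hydroxymethyl group.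

Step 5
Reactants: 7 (Z)-3-iodo-2-methylprop-2-en-1-ol
Product: 8 (Z)-3-iodo-2-methylprop-2-enal
Conditions: MnO2, CH2Cl2, rt, dark; used at once
Reagents that add atoms: none
Why: Neutral allylic oxidation should give the enal without Z to E isomerisation of the β-iodoenal.

Step 6
Reactants: 9 2-(diethoxyphosphoryl)acetic acid; 10 4-benzyloxazolidin-2-one (whichever enantiomer leads to the 3S adduct 14 in step 8)
Product: 11 4-benzyl-3-[2-(diethoxyphosphoryl)acetyl]oxazolidin-2-one
Conditions: PivCl, Et3N, THF, −20 °C; then 10, LiCl, rt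
Reagents that add atoms: none
Why: N-Acylation of the oxazolidinone by the mixed pivalic anhydride of the acid is a standard way to make the phosphonate imide.

Step 7
Reactants: 8 (Z)-3-iodo-2-methylprop-2-enal; 11 4-benzyl-3-[2-(diethoxyphosphoryl)acetyl]oxazolidin-2-one
Product: 12 4-benzyl-3-[(2E,4Z)-5-iodo-4-methylpenta-2,4-dienoyl]oxazolidin-2-one
Conditions: LiCl, i-Pr2NEt, MeCN, 0 °C → rt
Reagents that add atoms: none
Why: Horner–Wadsworth–Emmons olefination under Masamune–Roush conditions should give the (2E)-enoyl imide and leave the base-sensitive (Z)-iodoalkene intact.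

Step 8
Reactants: 5 2-methoxy-3,5,6-trimethyl-4H-pyran-4-one; 12 4-benzyl-3-[(2E,4Z)-5-iodo-4-methylpenta-2,4-dienoyl]oxazolidin-2-one
Product: 14 4-benzyl-3-[(3S,4Z)-5-iodo-3-[(6-methoxy-3,5-dimethyl-4-oxo-4H-pyran-2-yl)methyl]-4-methylpent-4-enoyl]oxazolidin-2-one, via silyl dienol ether 13 (not isolated)
Conditions: 5, LiN(SiMe3)2, THF, −78 °C; TMSCl; volatiles removed, CH2Cl2; then 12, TiCl4, −78 °C; aq. NaHCO3
Reagents that add atoms: none
Why: Vinylogous Mukaiyama–Michael addition of the pyrone-derived silyl dienol ether through its exocyclic methylene carbon to the TiCl4-chelated s-cis N-enoyl oxazolidinone should occur on the face opposite to the benzyl group and set C1, with 1,4-addition favoured because the chelated carbonyl activates the β-carbon most strongly.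

Step 9
Reactants: 14 Michael adduct (imide)
Product: 15 (3R,4Z)-5-iodo-3-[(6-methoxy-3,5-dimethyl-4-oxo-4H-pyran-2-yl)methyl]-4-methylpent-4-en-1-ol
Conditions: LiBH4, MeOH (1 equiv), THF, 0 °C
Reagents that add atoms: none
Why: Reductive removal of the auxiliary at the exocyclic imide carbonyl should give the primary alcohol, while the vinylogous-ester pyrone and the vinyl iodide are expected to be inert.

Step 10
Reactants: 15 iodo alcohol
Product: 16 tert-butyl{[(3R,4Z)-5-iodo-3-[(6-methoxy-3,5-dimethyl-4-oxo-4H-pyran-2-yl)methyl]-4-methylpent-4-en-1-yl]oxy}dimethylsilane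
Conditions: TBSCl, imidazole, DMF, rt
Reagents that add atoms: tert-butyldimethylsilyl chloride CC(C)(C)[Si](C)(C)Cl
Why: Standard silylation protects the primary alcohol against the basic conditions of the key step.

Step 11
Reactants: 17 prop-1-yn-1-ylmagnesium bromide; 18 benzyl(chloro)dimethylsilane
Product: 19 benzyl(dimethyl)(prop-1-yn-1-yl)silane
Conditions: THF, 0 °C → rt
Reagents that add atoms: none
Why: Substitution at silicon by the alkynyl Grignard reagent gives the silylalkyne, and the benzyldimethylsilyl group is chosen because fluoride later removes it from a vinylic carbon under mild conditions.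

Step 12
Reactants: 16 (Z)-vinyl iodide silyl ether; 19 benzyl(dimethyl)(prop-1-yn-1-yl)silane (3 equiv)
Product: 21 tert-butyl{2-[(1S,6R)-5-[benzyl(dimethyl)silyl]-6-(6-methoxy-3,5-dimethyl-4-oxo-4H-pyran-2-yl)-2,4,6-trimethylcyclohexa-2,4-dien-1-yl]ethoxy}dimethylsilane, via cyclohexadiene 20 (not isolated)
Conditions: Pd(OAc)2 (10 mol %), PPh3 (20 mol %), n-Bu4NCl, Cs2CO3, DMF, 80 °C; then MeI, 0 °C → rt
Reagents that add atoms: iodomethane CI
Why: Proposed new method: oxidative addition of zerovalent palladium to the (Z)-vinyl iodide is followed by syn-carbopalladation of alkyne 19 with the silyl group next to palladium (C3–C4 bond), palladation of the caesium pyranolate at the pyrone-activated methylene and C(sp2)–C(sp3) reductive elimination (C5–C6 bond), so that a propyne unit is inserted between C3 and C6. The closest known reaction type is the Larock-type carboannulation of internal alkynes by aryl or vinyl halides carrying a malonate-type carbon pronucleophile, together with palladium-catalysed γ-alkenylation of vinylogous enolates. The six-membered ring closes by reductive elimination from a seven-membered palladacycle (formal [4+2] annulation), whereas closure without alkyne insertion would give a cyclobutene and is not expected. Regioselectivity of the insertion should be secured by the bulky silyl group, which also blocks a second insertion, and the cis arrangement of C1 and C4 on C2=C3 is carried over from the (Z)-iodide. The doubly activated C6–H of 20 is deprotonated under the reaction conditions, and iodomethane should alkylate the planar pyranolate at C6 on the face opposite to the C1 side chain, which allylic 1,3-strain holds pseudoaxial, so that the quaternary centre is set with methyl trans to the side chain. The C1 stereocentre is not touched.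

Step 13
Reactants: 21 silylated cyclohexadiene
Product: 22 2-[(1S,6R)-6-(6-methoxy-3,5-dimethyl-4-oxo-4H-pyran-2-yl)-2,4,6-trimethylcyclohexa-2,4-dien-1-yl]ethan-1-ol
Conditions: TBAF (5 equiv), THF, 0 → 40 °C
Reagents that add atoms: none
Why: Fluoride should cleave the silyl ether and, after debenzylation at silicon, protodesilylate the vinylsilane with retention, so that one operation unmasks the alcohol and C5–H, while the quaternary C6 prevents base-induced diene migration.

Step 14
Reactants: 22 diene alcohol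
Product: 23 2-[(1R,4R,5R,6S)-4-(6-methoxy-3,5-dimethyl-4-oxo-4H-pyran-2-yl)-2,4,6-trimethyl-7-oxabicyclo[4.1.0]hept-2-en-5-yl]ethan-1-ol
Conditions: dimethyldioxirane (1.1 equiv), acetone, −40 → −20 °C
Reagents that add atoms: dimethyldioxirane CC1(C)OO1
Why: Electrophilic epoxidation should take place at the more accessible C2=C3 bond (C4=C5 is flanked by the quaternary, pyrone-bearing C6) from the face opposite to the cis-disposed C1 side chain and C6 pyrone, which sets C2 and C3 by substrate control, and the neutral reagent spares the vinyl epoxide.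

Step 15
Reactants: 23 epoxy alcohol
Product: 24 2-[(1R,4R,5R,6S)-4-(6-methoxy-3,5-dimethyl-4-oxo-4H-pyran-2-yl)-2,4,6-trimethyl-7-oxabicyclo[4.1.0]hept-2-en-5-yl]acetaldehyde
Conditions: Dess–Martin periodinane, NaHCO3, CH2Cl2, 0 °C → rt
Reagents that add atoms: none
Why: Buffered Dess–Martin oxidation converts the primary alcohol into the aldehyde under conditions that acid-sensitive vinyl epoxides tolerate.

Step 16
Reactants: 24 epoxy aldehyde
Product: 25 2-[(1R,4R,5S,6S)-4-(6-methoxy-3,5-dimethyl-4-oxo-4H-pyran-2-yl)-2,4,6-trimethyl-7-oxabicyclo[4.1.0]hept-2-en-5-yl]prop-2-enal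
Conditions: N,N-dimethylmethyleneiminium iodide, Et3N, CH2Cl2, rt
Reagents that add atoms: N,N-dimethylmethyleneiminium iodide C=[N+](C)C.[I-]
Why: Eschenmoser methylenation (Mannich reaction of the aldehyde enol, then loss of dimethylamine) should give the 2-substituted acrolein, and C1 is not enolisable and keeps its configuration (the change of descriptor is only a change of priorities).

Step 17
Reactants: 25 enal; 26 pentan-3-one
Product: 29 (4R,5R)-5-hydroxy-6-[(1R,4R,5R,6S)-4-(6-methoxy-3,5-dimethyl-4-oxo-4H-pyran-2-yl)-2,4,6-trimethyl-7-oxabicyclo[4.1.0]hept-2-en-5-yl]-4-methylhept-6-en-3-one (target), via enol borinate 27 (not isolated), via boron aldolate 28 (not isolated)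
Conditions: 26, (+)-Ipc2BOTf, i-Pr2NEt, CH2Cl2, −78 °C; then 25, −78 → −20 °C; pH 7 buffer, MeOH, H2O2, 0 °C
Reagents that add atoms: none
Why: In this diisopinocampheylboron aldol the (Z)-enol borinate should add through a chair Zimmerman–Traxler transition state to give the syn adduct, and the (+)-Ipc ligands should direct it to the Re face of the aldehyde (reagent control), setting the (R)-carbinol and the (R)-methyl centre.

**Compound list**

1 | ethyl 2-methyl-3-oxopentanoate | CCOC(=O)C(C)C(=O)CC | starting material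
2 | N-methoxy-N-methylacetamide | CC(=O)N(C)OC | starting material
3 | ethyl 2,4-dimethyl-3,5-dioxohexanoate | CCOC(=O)C(C)C(=O)C(C)C(C)=O | intermediate
4 | 4-hydroxy-3,5,6-trimethyl-2H-pyran-2-one | Cc1oc(=O)c(C)c(O)c1C | intermediate
5 | 2-methoxy-3,5,6-trimethyl-4H-pyran-4-one | COc1oc(C)c(C)c(=O)c1C | intermediate
6 | prop-2-yn-1-ol | OCC#C | starting material
7 | (Z)-3-iodo-2-methylprop-2-en-1-ol | OC/C(C)=C\I | intermediate
8 | (Z)-3-iodo-2-methylprop-2-enal | O=C/C(C)=C\I | intermediate
9 | 2-(diethoxyphosphoryl)acetic acid | CCOP(=O)(CC(=O)O)OCC | starting material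
10 | 4-benzyloxazolidin-2-one (one enantiomer; auxiliary stereochemistry not shown here or in 11, 12 and 14) | O=C1NC(Cc2ccccc2)CO1 | starting material
11 | 4-benzyl-3-[2-(diethoxyphosphoryl)acetyl]oxazolidin-2-one | CCOP(=O)(CC(=O)N1C(Cc2ccccc2)COC1=O)OCC | intermediate
12 | 4-benzyl-3-[(2E,4Z)-5-iodo-4-methylpenta-2,4-dienoyl]oxazolidin-2-one | O=C(/C=C/C(C)=C\I)N1C(Cc2ccccc2)COC1=O | intermediate
13 | [(6-methoxy-3,5-dimethyl-2-methylidene-2H-pyran-4-yl)oxy]trimethylsilane (silyl dienol ether of 5) | C=C1OC(OC)=C(C)C(O[Si](C)(C)C)=C1C | intermediate (not isolated)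
14 | 4-benzyl-3-[(3S,4Z)-5-iodo-3-[(6-methoxy-3,5-dimethyl-4-oxo-4H-pyran-2-yl)methyl]-4-methylpent-4-enoyl]oxazolidin-2-one | O=C(C[C@H](Cc1oc(OC)c(C)c(=O)c1C)/C(C)=C\I)N1C(Cc2ccccc2)COC1=O | intermediate
15 | (3R,4Z)-5-iodo-3-[(6-methoxy-3,5-dimethyl-4-oxo-4H-pyran-2-yl)methyl]-4-methylpent-4-en-1-ol | OCC[C@H](Cc1oc(OC)c(C)c(=O)c1C)/C(C)=C\I | intermediate
16 | tert-butyl{[(3R,4Z)-5-iodo-3-[(6-methoxy-3,5-dimethyl-4-oxo-4H-pyran-2-yl)methyl]-4-methylpent-4-en-1-yl]oxy}dimethylsilane | CC(C)(C)[Si](C)(C)OCC[C@H](Cc1oc(OC)c(C)c(=O)c1C)/C(C)=C\I | intermediate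
17 | prop-1-yn-1-ylmagnesium bromide | CC#C[Mg]Br | starting material
18 | benzyl(chloro)dimethylsilane | C[Si](C)(Cl)Cc1ccccc1 | starting material
19 | benzyl(dimethyl)(prop-1-yn-1-yl)silane | CC#C[Si](C)(C)Cc1ccccc1 | intermediate
20 | tert-butyl{2-[(1R)-5-[benzyl(dimethyl)silyl]-6-(6-methoxy-3,5-dimethyl-4-oxo-4H-pyran-2-yl)-2,4-dimethylcyclohexa-2,4-dien-1-yl]ethoxy}dimethylsilane (C6 not defined; present largely as its caesium pyranolate) | CC(C)(C)[Si](C)(C)OCC[C@H]1C(C)=CC(C)=C([Si](C)(C)Cc2ccccc2)C1c1oc(OC)c(C)c(=O)c1C | intermediate (not isolated)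
21 | tert-butyl{2-[(1S,6R)-5-[benzyl(dimethyl)silyl]-6-(6-methoxy-3,5-dimethyl-4-oxo-4H-pyran-2-yl)-2,4,6-trimethylcyclohexa-2,4-dien-1-yl]ethoxy}dimethylsilane (side chain and pyrone cis) | CC(C)(C)[Si](C)(C)OCC[C@H]1C(C)=CC(C)=C([Si](C)(C)Cc2ccccc2)[C@@]1(C)c1oc(OC)c(C)c(=O)c1C | intermediate
22 | 2-[(1S,6R)-6-(6-methoxy-3,5-dimethyl-4-oxo-4H-pyran-2-yl)-2,4,6-trimethylcyclohexa-2,4-dien-1-yl]ethan-1-ol | OCC[C@H]1C(C)=CC(C)=C[C@@]1(C)c1oc(OC)c(C)c(=O)c1C | intermediate
23 | 2-[(1R,4R,5R,6S)-4-(6-methoxy-3,5-dimethyl-4-oxo-4H-pyran-2-yl)-2,4,6-trimethyl-7-oxabicyclo[4.1.0]hept-2-en-5-yl]ethan-1-ol (oxirane oxygen trans to side chain and pyrone) | OCC[C@H]1[C@]2(C)O[C@@H]2C(C)=C[C@@]1(C)c1oc(OC)c(C)c(=O)c1C | intermediate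
24 | 2-[(1R,4R,5R,6S)-4-(6-methoxy-3,5-dimethyl-4-oxo-4H-pyran-2-yl)-2,4,6-trimethyl-7-oxabicyclo[4.1.0]hept-2-en-5-yl]acetaldehyde | O=CC[C@H]1[C@]2(C)O[C@@H]2C(C)=C[C@@]1(C)c1oc(OC)c(C)c(=O)c1C | intermediate
25 | 2-[(1R,4R,5S,6S)-4-(6-methoxy-3,5-dimethyl-4-oxo-4H-pyran-2-yl)-2,4,6-trimethyl-7-oxabicyclo[4.1.0]hept-2-en-5-yl]prop-2-enal | C=C(C=O)[C@H]1[C@]2(C)O[C@@H]2C(C)=C[C@@]1(C)c1oc(OC)c(C)c(=O)c1C | intermediate
26 | pentan-3-one | CCC(=O)CC | starting material
27 | (Z)-pent-2-en-3-yl (+)-diisopinocampheylborinate | C/C=C(\OB([C@H]1C[C@H]2C[C@@H]([C@@H]1C)C2(C)C)[C@H]1C[C@H]2C[C@@H]([C@@H]1C)C2(C)C)CC | intermediate (not isolated)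
28 | O-(diisopinocampheylboryl) aldolate of 29 | C=C([C@H](OB([C@H]1C[C@H]2C[C@@H]([C@@H]1C)C2(C)C)[C@H]1C[C@H]2C[C@@H]([C@@H]1C)C2(C)C)[C@@H](C)C(=O)CC)[C@H]1[C@]2(C)O[C@@H]2C(C)=C[C@@]1(C)c1oc(OC)c(C)c(=O)c1C | intermediate (not isolated)
29 | (4R,5R)-5-hydroxy-6-[(1R,4R,5R,6S)-4-(6-methoxy-3,5-dimethyl-4-oxo-4H-pyran-2-yl)-2,4,6-trimethyl-7-oxabicyclo[4.1.0]hept-2-en-5-yl]-4-methylhept-6-en-3-one | C=C([C@H](O)[C@@H](C)C(=O)CC)[C@H]1[C@]2(C)O[C@@H]2C(C)=C[C@@]1(C)c1oc(OC)c(C)c(=O)c1C | target

**Step count and risks**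

Total step count: 17. Longest linear sequence: 12 steps (6 → 7 → 8 → 12 → 14 → 15 → 16 → 21 → 22 → 23 → 24 → 25 → 29; the branch from 1 through 5 is equally long).

Steps most likely to fail:

1. Step 12 (proposed new method). The vinylogous pyranolate may fail to capture the hindered, silyl-bearing dienylpalladium species, so that protodepalladation or alkyne oligomerisation takes over, or the delocalised anion may be methylated on oxygen or isomerise the diene before alkylation. The fallback uses known reactions, sets out from 16 and comes back at 22. Stille coupling of 16 (Pd(PPh3)4, CuI, DMF) with tributyl[(Z)-1-(trimethylsilyl)prop-1-en-2-yl]stannane F1, itself available by Pd(PPh3)4-catalysed syn-silylstannation of propyne with tributyl(trimethylsilyl)stannane, should give the (Z,Z)-dienylsilane F2. Ipso-iododesilylation with N-iodosuccinimide (retention) would give the (Z,Z)-dienyl iodide F3. Intramolecular palladium-catalysed γ-alkenylation of the pyrone methylene (Pd(PPh3)4, Cs2CO3, THF, 65 °C), followed by iodomethane in the same flask, would give the C5-unsubstituted, C6-methylated cyclohexadiene silyl ether F4. TBAF then gives 22.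

2. Step 8. Competing 1,6-addition with loss of iodide, erosion of facial selectivity if the chelate is not maintained, or Lewis acid-induced desilylation of the dienol ether before addition may spoil the conjugate addition. The fallback sets out from 8 and comes back at 15. Knoevenagel condensation of 8 with dimethyl malonate (TiCl4, pyridine) would give dimethyl 2-[(2Z)-3-iodo-2-methylprop-2-en-1-ylidene]propanedioate F5, whose doubly activated β-carbon favours 1,4-addition. Catalyst-controlled Mukaiyama–Michael addition of 13, with the tert-butyl-bis(oxazoline) complex of Cu(SbF6)2 in the ligand enantiomer that gives the (S)-adduct, would give the malonate F6. Krapcho dealkoxycarbonylation (LiCl, wet DMSO, 120 °C) would give the methyl ester F7, and LiBH4 reduction returns to 15.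

3. Step 14. Loss of site selectivity between the two ring alkenes, over-oxidation to a bis-epoxide, or opening of the vinyl epoxide may occur. The fallback sets out from 21 and comes back at 23. Epoxidation of 21 with dimethyldioxirane, while C4=C5 still carries the bulky benzyldimethylsilyl group and is sterically shielded, should give the silylated vinyl epoxide F8; TBAF then removes both silyl groups and gives 23 directly.

Further compounds
F1 | step 12 | tributyl[(Z)-1-(trimethylsilyl)prop-1-en-2-yl]stannane | C[Si](C)(C)/C=C(/C)[Sn](CCCC)(CCCC)CCCC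
F2 | step 12 | tert-butyl{[(3R,4Z,6Z)-3-[(6-methoxy-3,5-dimethyl-4-oxo-4H-pyran-2-yl)methyl]-4,6-dimethyl-7-(trimethylsilyl)hepta-4,6-dien-1-yl]oxy}dimethylsilane | CC(C)(C)[Si](C)(C)OCC[C@H](Cc1oc(OC)c(C)c(=O)c1C)/C(C)=C\C(C)=C/[Si](C)(C)C
F3 | step 12 | tert-butyl{[(3R,4Z,6Z)-7-iodo-3-[(6-methoxy-3,5-dimethyl-4-oxo-4H-pyran-2-yl)methyl]-4,6-dimethylhepta-4,6-dien-1-yl]oxy}dimethylsilane | CC(C)(C)[Si](C)(C)OCC[C@H](Cc1oc(OC)c(C)c(=O)c1C)/C(C)=C\C(C)=C/I
F4 | step 12 | tert-butyl{2-[(1S,6R)-6-(6-methoxy-3,5-dimethyl-4-oxo-4H-pyran-2-yl)-2,4,6-trimethylcyclohexa-2,4-dien-1-yl]ethoxy}dimethylsilane | CC(C)(C)[Si](C)(C)OCC[C@H]1C(C)=CC(C)=C[C@@]1(C)c1oc(OC)c(C)c(=O)c1C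
F5 | step 8 | dimethyl 2-[(2Z)-3-iodo-2-methylprop-2-en-1-ylidene]propanedioate | COC(=O)C(=C/C(C)=C\I)C(=O)OC
F6 | step 8 | dimethyl 2-[(2S,3Z)-4-iodo-1-(6-methoxy-3,5-dimethyl-4-oxo-4H-pyran-2-yl)-3-methylbut-3-en-2-yl]propanedioate | COC(=O)C(C(=O)OC)[C@H](Cc1oc(OC)c(C)c(=O)c1C)/C(C)=C\I
F7 | step 8 | methyl (3S,4Z)-5-iodo-3-[(6-methoxy-3,5-dimethyl-4-oxo-4H-pyran-2-yl)methyl]-4-methylpent-4-enoate | COC(=O)C[C@H](Cc1oc(OC)c(C)c(=O)c1C)/C(C)=C\I
F8 | step 14 | C2–C3 epoxide of 21 (oxirane oxygen trans to side chain and pyrone; both silyl groups retained) | CC(C)(C)[Si](C)(C)OCC[C@H]1[C@]2(C)O[C@@H]2C(C)=C([Si](C)(C)Cc3ccccc3)[C@@]1(C)c1oc(OC)c(C)c(=O)c1C
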